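## Analysis of the target

Kanzonol T is an isoflavone: ring A is fused to the pyranone ring C, and C3 carries ring B. Ring B is fused through C3' and C4' to a 2,2-dimethyl-2H-pyran (an angular chromene) and keeps a free hydroxyl at C2'. Ring A is of the phloroglucinol type: O1, the C5 hydroxyl and the C7 hydroxyl sit on alternate carbons, and C6, between the two hydroxyls, bears a 3-hydroxy-3-methylbutyl chain (a hydrated prenyl group). The molecule has no stereocentre; the only geometric element is the cis double bond held in the pyran ring.

The sensitive groups are the styrene-like chromene double bond (hydrogenation, electrophiles, strong acid), the tertiary alcohol (acid can dehydrate it or cyclise it onto the C5 or C7 hydroxyl to a chroman) and three phenols, one of them chelated to the C4 carbonyl. The difficulty is that the three ring A oxygens are chemically alike. A classical ring closure of a 2,4,6-trioxygenated deoxybenzoin can use either ortho oxygen, so a chain placed between two oxygens can end at C6 or at C8. Ring B in addition needs the angular rather than the linear pyran.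

The strategy rests on C8a. It is ortho to the C4 carbonyl (through C4a) and meta to both the C5 and the C7 oxygen, so it is the one ring A carbon at which an oxygen nucleophile can enter by addition–elimination. If C8a carries fluorine from the first intermediate on, O1 is never a phenol beside the other two, and C6 is simply the carbon between the two real oxygens.

## Retrosynthetic reasoning

**25 back to 24.** The last operation only removes three methoxymethyl acetals and one triethylsilyl ether. No skeletal bond is involved. The phenols and the tertiary alcohol stay masked until then because they would quench the organometallic reagents and bases used earlier.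

**24 back to 23 (O1–C8a).** Ring C is opened at the O1–C8a bond. The other bonds of ring C are C–C bonds that are easy to make in open-chain form, whereas O1–C8a is the bond that decides which ring A oxygen becomes the ring oxygen. Cutting here gives the fluoro hydroxymethylene ketone 23. The forward reaction has to arylate the formyl-derived enolate oxygen at C8a and nowhere else.

**23 back to 22 (C2–C3).** C2 is a one-carbon unit at the formic acid level. It is removed by a retro-Claisen disconnection to the deoxybenzoin 22. It is put on last before the closure because the formyl ketone is the least robust intermediate of the route.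

**22 back to 21, then to 11 and 20 (C3–C4).** The ketone is taken back to the carbinol 21, and the C3–C4 bond is cut to the ring A aldehyde 11 and the ring B benzylzinc reagent 20, made from the chloride 19. An acylation of ring A by an arylacetic acid was not chosen, because it needs free phenols and acid and cannot respect the fluorine. The aldehyde 11 has no enolisable hydrogen and takes a soft benzylic nucleophile cleanly.

**11 back to 9 (C4–C4a).** The formyl group is removed to the arene 9 through the aryllithium 10. Once the chain sits at C6, the two remaining ring positions of 9 are equivalent, each flanked by fluorine and an acetal oxygen, so this metalation has no regiochemical question.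

**9 back to 3 and 4 (C6–C1'').** The silyl ether is taken off (8), the tertiary alcohol is traced to the prenyl olefin 6 through the organomercurial 7, and the aryl–allyl bond is cut to the bis-acetal 3 and prenyl bromide 4 through the aryllithium 5. The forward metalation must pick the carbon between the two acetal oxygens rather than a carbon next to fluorine.

**3 back to 1.** The acetals come from the diol 2, and 2 from the dimethyl ether 1. Methyl ethers are exchanged at the start because they could not be removed at the end beside the chromene and the tertiary alcohol.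

**19 back to 12 and 13.** The chloride 19 comes from the alcohol 17 through the mesylate 18, 17 from the aldehyde 16, and 16 from the phenol 15. The pyran ring of 15 is cut at the aryl–CH bond and the O–CMe2 bond to 2,4-dihydroxybenzaldehyde 12 and prenal 13, through the ortho-quinone methide 14. The formyl carbon of 12 ends as C3 of the isoflavone.

## Alternatives that were turned down

**Alternative 1:** Ring A is cut at C7–C8 and C5–C6. This leads to the pyranone ester A2 (ring C with ring B attached, C8 as its 2-methyl group, C5 as its ester carbon) and the lactone A3 (carbonyl as C7, α-carbon as C6). In the forward step a lithium amide base makes the lateral carbanion of A2, which opens A3 at its carbonyl. A second deprotonation at the former lactone α-carbon and Claisen closure onto the ester give the aromatic ring, and the product is A1.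

- For it: ring A appears in one step with the chain fixed at C6 by connectivity. Ring A needs no protecting group, the tertiary alcohol comes free from the lactone, and only one acetal remains to be removed. In convergence and in protecting-group economy it is stronger than the chosen route.
- Against it: the lateral carbanion of A2 is a stabilised, weak nucleophile and A3 has acidic α-hydrogens, so proton transfer competes with acylation. The first acylation product is more acidic than A2 and uses up base. The dianion has to form next to an alkoxide-bearing chain. The 4-pyranone is itself open to nucleophilic ring opening at C2. Two C–C bonds must form in sequence in one flask, and A2 needs its own multistep synthesis.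
- Comparison: the chosen route is longer and uses four protecting groups, but its one uncertain step forms a single C–O bond intramolecularly in a reaction type known for this substrate class.

**Alternative 2:** The pyran ring of ring B is cut at three bonds: aryl–CH at C3', aryl–O at C4' and O–CMe2. This leads to a 3-alkoxybenzyne, released by fluoride from the silyl triflate A5, and prenal 13. The aryne adds the aldehyde C=O in a [2+2] sense, the benzoxete opens to an ortho-quinone methide, and oxa-6π closure gives the chromene A4.

- For it: the aldehyde oxygen attacks the aryne carbon remote from the alkoxy group, so the angular fusion is fixed by the aryne itself and a linear isomer cannot form. On this point it is more certain than the chosen route, which relies on the chelated 2-hydroxyl of 12 to direct the closure in step 7.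
- Against it: A4 lacks the carbon that becomes C3, so a further metalation and formylation are needed. A5 takes several steps to make. The enal can also react with the aryne through its C=C bond or its allylic hydrogens.
- Comparison: the key step is spent on a small fragment that the chosen route reaches in one step (15 from 12 and 13), with the formyl handle already in place. The real problem of the target, the ring A oxygens and the closure of ring C, is left untouched.

**Alternative 3:** Ring B is cut at C1'–C2', C2'–C3' and C4'–C5', with C5'–C6' arising by migration. This leads to the diazo ketone A7, built on a finished chromone, and the siloxyalkyne A8. Irradiation causes Wolff rearrangement to a vinylketene, which adds A8. On warming, the cyclobutenone opens and the dienylketene closes to the phenol A6.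

- For it: the two ring B oxygens come out differentiated (free 2'-hydroxyl, silylated 4'-oxygen) with the prenyl group between them, and the step is convergent. That differentiation is stronger than anything the chosen route offers for ring B.
- Against it: rings A and C must already exist, so the ring A oxygen problem needs a separate solution. A7 combines a diazo ketone with a photoactive chromone enone, and the olefin of A8 can intercept the ketene. After A6 the pyran still has to be made: protect the 2'-hydroxyl, remove the silyl group, cyclise oxidatively, deprotect.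
- Comparison: this is several steps after the key step, against one in the chosen route, and photochemistry replaces a thermal base-mediated closure. The chosen route does not need the differentiation because the pyran is formed before ring B is attached.

Key step: step 14

Remark: the target has no stereocentre. Compounds 7 and 21 are racemates whose stereocentres are removed later, and 14 and 23 are drawn in the geometry that reacts.

## Route

Step 1
Reactants: 1 1-fluoro-3,5-dimethoxybenzene
Product: 2 5-fluorobenzene-1,3-diol
Conditions: BBr3, CH2Cl2, −78 °C → rt; then H2O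
Reagents that add atoms: none
Why: Lewis acid cleavage of aryl methyl ethers (BBr3 demethylation); the aryl fluoride is inert, and the methyl groups have to go now because they could not be removed late beside the chromene and the tertiary alcohol.

Step 2
Reactants: 2 5-fluorobenzene-1,3-diol
Product: 3 1-fluoro-3,5-bis(methoxymethoxy)benzene
Conditions: MOMCl, iPr2NEt, CH2Cl2, 0 °C → rt
Reagents that add atoms: chloromethyl methyl ether, COCCl
Why: O-alkylation of both phenols gives the bis-acetal, which directs both later lithiations and comes off under mild acid.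

Step 3
Reactants: 3 1-fluoro-3,5-bis(methoxymethoxy)benzene; 4 1-bromo-3-methylbut-2-ene (prenyl bromide)
Product: 6 5-fluoro-1,3-bis(methoxymethoxy)-2-(3-methylbut-2-en-1-yl)benzene, via aryllithium 5 (not isolated)
Conditions: n-BuLi, THF, −40 → −20 °C; CuBr·SMe2 (10 mol %), then 4, −40 → 0 °C
Reagents that add atoms: none
Why: Directed ortho-metalation under coordination control (no amine additive) should lithiate the carbon held between the two acetal oxygens, and the copper-catalysed allylation of 5 at the primary carbon gives the linear prenyl arene.

Step 4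
Reactants: 6 5-fluoro-1,3-bis(methoxymethoxy)-2-(3-methylbut-2-en-1-yl)benzene
Product: 8 4-[4-fluoro-2,6-bis(methoxymethoxy)phenyl]-2-methylbutan-2-ol, via organomercury acetate 7 (not isolated)
Conditions: Hg(OAc)2, THF/H2O, 0 °C → rt; then aq. NaOH, NaBH4, 0 °C
Reagents that add atoms: water, O
Why: Oxymercuration–demercuration adds water to the trisubstituted olefin in the Markovnikov sense to give the tertiary alcohol; NaBH4 replaces mercury by hydrogen, which also erases the stereocentre of 7.

Step 5
Reactants: 8 4-[4-fluoro-2,6-bis(methoxymethoxy)phenyl]-2-methylbutan-2-ol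
Product: 9 triethyl({4-[4-fluoro-2,6-bis(methoxymethoxy)phenyl]-2-methylbutan-2-yl}oxy)silane
Conditions: TESOTf, 2,6-lutidine, CH2Cl2, −78 °C
Reagents that add atoms: triethylsilyl trifluoromethanesulfonate, CC[Si](CC)(CC)OS(=O)(=O)C(F)(F)F
Why: Silylation of a tertiary alcohol needs the silyl triflate; at −78 °C with a hindered base the alcohol should react far faster than the aryl acetals, and the ether keeps the alcohol from quenching the organometallic reagents that follow.

Step 6
Reactants: 9 triethyl({4-[4-fluoro-2,6-bis(methoxymethoxy)phenyl]-2-methylbutan-2-yl}oxy)silane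
Product: 11 6-fluoro-2,4-bis(methoxymethoxy)-3-[3-methyl-3-(triethylsilyloxy)butyl]benzaldehyde, via aryllithium 10 (not isolated)
Conditions: s-BuLi, THF, −78 °C; DMF, −78 → −20 °C; aq. NH4Cl
Reagents that add atoms: N,N-dimethylformamide, CN(C)C=O
Why: Directed ortho-metalation at one of the two equivalent ring positions left, each activated by fluorine and an acetal oxygen, followed by formylation with the formamide; held at −78 °C, 10 should not lose LiF to an aryne.

Step 7
Reactants: 12 2,4-dihydroxybenzaldehyde; 13 3-methylbut-2-enal (prenal)
Product: 15 5-hydroxy-2,2-dimethyl-2H-chromene-6-carbaldehyde, via ortho-quinone methide 14 (not isolated)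
Conditions: Ca(OH)2, MeOH, rt
Reagents that add atoms: none
Why: Base-mediated chromenylation: the phenoxide attacks the enal through C3 (between the two oxygens), water is lost to give 14, and oxa-6π electrocyclisation closes the pyran. The 2-hydroxyl is tied to the formyl group by a hydrogen bond, so closure goes through the 4-oxygen and the angular chromene results.

Step 8
Reactants: 15 5-hydroxy-2,2-dimethyl-2H-chromene-6-carbaldehyde
Product: 16 5-(methoxymethoxy)-2,2-dimethyl-2H-chromene-6-carbaldehyde
Conditions: MOMCl, iPr2NEt, CH2Cl2, 0 °C → reflux
Reagents that add atoms: chloromethyl methyl ether, COCCl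
Why: O-alkylation of the chelated phenol, so that it cannot protonate the benzylzinc reagent or consume base later.

Step 9
Reactants: 16 5-(methoxymethoxy)-2,2-dimethyl-2H-chromene-6-carbaldehyde
Product: 17 [5-(methoxymethoxy)-2,2-dimethyl-2H-chromen-6-yl]methanol
Conditions: NaBH4, MeOH, 0 °C
Reagents that add atoms: none
Why: Hydride reduction of the aryl aldehyde; the chromene olefin and the acetal are inert to NaBH4.

Step 10
Reactants: 17 [5-(methoxymethoxy)-2,2-dimethyl-2H-chromen-6-yl]methanol
Product: 19 6-(chloromethyl)-5-(methoxymethoxy)-2,2-dimethyl-2H-chromene, via benzylic mesylate 18 (not isolated)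
Conditions: MsCl, Et3N, LiCl, THF, 0 °C → rt; used crude
Reagents that add atoms: lithium chloride, [Li+].[Cl-]; methanesulfonyl chloride, CS(=O)(=O)Cl (chloride source only, its mesyl group leaves with 18)
Why: Mesylation followed by chloride displacement in the same flask under basic conditions; the electron-rich benzylic chloride is not purified but taken straight into step 11.

Step 11
Reactants: 19 6-(chloromethyl)-5-(methoxymethoxy)-2,2-dimethyl-2H-chromene; 11 6-fluoro-2,4-bis(methoxymethoxy)-3-[3-methyl-3-(triethylsilyloxy)butyl]benzaldehyde
Product: 21 racemic 1-{6-fluoro-2,4-bis(methoxymethoxy)-3-[3-methyl-3-(triethylsilyloxy)butyl]phenyl}-2-[5-(methoxymethoxy)-2,2-dimethyl-2H-chromen-6-yl]ethan-1-ol, via benzylzinc chloride 20 (not isolated)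
Conditions: Zn dust, LiCl, THF, 0 → 25 °C; then 11, MgCl2, THF, 0 → 25 °C; aq. NH4Cl
Reagents that add atoms: none
Why: LiCl-assisted insertion of zinc into the benzylic C–Cl bond gives 20 with little homocoupling, and MgCl2-promoted 1,2-addition to the non-enolisable aldehyde forms the C3–C4 bond; the carbinol centre is racemic and is removed in step 12.

Step 12
Reactants: 21 racemic 1-{6-fluoro-2,4-bis(methoxymethoxy)-3-[3-methyl-3-(triethylsilyloxy)butyl]phenyl}-2-[5-(methoxymethoxy)-2,2-dimethyl-2H-chromen-6-yl]ethan-1-ol
Product: 22 1-{6-fluoro-2,4-bis(methoxymethoxy)-3-[3-methyl-3-(triethylsilyloxy)butyl]phenyl}-2-[5-(methoxymethoxy)-2,2-dimethyl-2H-chromen-6-yl]ethan-1-one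
Conditions: Dess–Martin periodinane, NaHCO3, CH2Cl2, 0 °C → rt
Reagents that add atoms: none
Why: Dess–Martin oxidation of the secondary benzylic alcohol under buffered conditions, which spare the acetals, the silyl ether and the chromene.

Step 13
Reactants: 22 1-{6-fluoro-2,4-bis(methoxymethoxy)-3-[3-methyl-3-(triethylsilyloxy)butyl]phenyl}-2-[5-(methoxymethoxy)-2,2-dimethyl-2H-chromen-6-yl]ethan-1-one
Product: 23 (Z)-1-{6-fluoro-2,4-bis(methoxymethoxy)-3-[3-methyl-3-(triethylsilyloxy)butyl]phenyl}-3-hydroxy-2-[5-(methoxymethoxy)-2,2-dimethyl-2H-chromen-6-yl]prop-2-en-1-one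
Conditions: NaH, HCO2Et, EtOH (cat.), THF, 0 °C → rt; aq. NH4Cl (pH about 6)
Reagents that add atoms: ethyl formate, CCOC=O
Why: Crossed Claisen condensation (C-formylation) of the benzylic ketone enolate with the non-enolisable formate, driven by the stabilised enolate of the formyl ketone; mild acidification gives the hydrogen-bonded Z enol. Any 24 formed already here is harmless.

Step 14
Reactants: 23 (Z)-1-{6-fluoro-2,4-bis(methoxymethoxy)-3-[3-methyl-3-(triethylsilyloxy)butyl]phenyl}-3-hydroxy-2-[5-(methoxymethoxy)-2,2-dimethyl-2H-chromen-6-yl]prop-2-en-1-one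
Product: 24 5,7-bis(methoxymethoxy)-3-[5-(methoxymethoxy)-2,2-dimethyl-2H-chromen-6-yl]-6-[3-methyl-3-(triethylsilyloxy)butyl]-4H-chromen-4-one
Conditions: K2CO3, DMF (dry, dilute), 4 Å MS, 90 °C
Reagents that add atoms: none
Why: K2CO3 deprotonates the enol of 23, and in DMF the loosely paired potassium enolate can turn about the C3–C4 bond so that the formyl-derived oxygen faces C8a. That oxygen adds to C8a to give a Meisenheimer anion whose charge lies on C4a, C6 and C8 and passes from C4a into the C4 carbonyl; loss of fluoride restores the arene and forms O1–C8a. The closest known reaction type is the base-mediated cyclisation of 2-fluorophenyl 1,3-dicarbonyl compounds to chromones, the oxygen analogue of the Grohe quinolone closure. Ring C closes as a six-membered ring by addition–elimination at an sp2 carbon; counted on the C4a=C8a bond that takes up the charge this is a 6-endo-trig attack, which is favourable. No stereocentre is formed. The step needs O-arylation by the formyl oxygen at C8a only: the ketone oxygen and the enolate carbon could reach C8a only through four-membered rings, fluorine is the single leaving group on ring A, and the acetal oxygens at C5 and C7 are meta to C8a, so they neither oppose the addition nor leave. Dry, dilute conditions hold back retro-Claisen loss of the formyl group and intermolecular substitution; fluoride set free may take off part of the triethylsilyl group, which does not matter because it falls in step 15.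

Step 15
Reactants: 24 5,7-bis(methoxymethoxy)-3-[5-(methoxymethoxy)-2,2-dimethyl-2H-chromen-6-yl]-6-[3-methyl-3-(triethylsilyloxy)butyl]-4H-chromen-4-one
Product: 25 Kanzonol T, 5,7-dihydroxy-3-(5-hydroxy-2,2-dimethyl-2H-chromen-6-yl)-6-(3-hydroxy-3-methylbutyl)-4H-chromen-4-one
Conditions: HCl (about 2 M) in MeOH/THF, rt → 40 °C
Reagents that add atoms: none
Why: Acid-catalysed acetal exchange moves the three methoxymethyl groups to methanol and solvolyses the silyl ether; dilute acid at moderate temperature should leave the chromene olefin and the tertiary alcohol intact.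

## Compound list

1 | 1-fluoro-3,5-dimethoxybenzene | COc1cc(F)cc(OC)c1 | starting material
2 | 5-fluorobenzene-1,3-diol | Oc1cc(F)cc(O)c1 | intermediate
3 | 1-fluoro-3,5-bis(methoxymethoxy)benzene | COCOc1cc(F)cc(OCOC)c1 | intermediate
4 | 1-bromo-3-methylbut-2-ene (prenyl bromide) | CC(C)=CCBr | starting material
5 | [4-fluoro-2,6-bis(methoxymethoxy)phenyl]lithium (formed in the flask) | [Li]c1c(OCOC)cc(F)cc1OCOC | intermediate
6 | 5-fluoro-1,3-bis(methoxymethoxy)-2-(3-methylbut-2-en-1-yl)benzene | COCOc1cc(F)cc(OCOC)c1CC=C(C)C | intermediate
7 | racemic {1-[4-fluoro-2,6-bis(methoxymethoxy)phenyl]-3-hydroxy-3-methylbutan-2-yl}mercury acetate (formed in the flask) | COCOc1cc(F)cc(OCOC)c1CC([Hg]OC(C)=O)C(C)(C)O | intermediate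
8 | 4-[4-fluoro-2,6-bis(methoxymethoxy)phenyl]-2-methylbutan-2-ol | COCOc1cc(F)cc(OCOC)c1CCC(C)(C)O | intermediate
9 | triethyl({4-[4-fluoro-2,6-bis(methoxymethoxy)phenyl]-2-methylbutan-2-yl}oxy)silane | COCOc1cc(F)cc(OCOC)c1CCC(C)(C)O[Si](CC)(CC)CC | intermediate
10 | {6-fluoro-2,4-bis(methoxymethoxy)-3-[3-methyl-3-(triethylsilyloxy)butyl]phenyl}lithium (formed in the flask) | [Li]c1c(F)cc(OCOC)c(CCC(C)(C)O[Si](CC)(CC)CC)c1OCOC | intermediate
11 | 6-fluoro-2,4-bis(methoxymethoxy)-3-[3-methyl-3-(triethylsilyloxy)butyl]benzaldehyde | O=Cc1c(F)cc(OCOC)c(CCC(C)(C)O[Si](CC)(CC)CC)c1OCOC | intermediate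
12 | 2,4-dihydroxybenzaldehyde | O=Cc1ccc(O)cc1O | starting material
13 | 3-methylbut-2-enal (prenal) | CC(C)=CC=O | starting material
14 | (3Z)-2-hydroxy-3-(3-methylbut-2-en-1-ylidene)-4-oxocyclohexa-1,5-diene-1-carbaldehyde (formed in the flask) | O=CC1=C(O)/C(=C/C=C(C)C)C(=O)C=C1 | intermediate
15 | 5-hydroxy-2,2-dimethyl-2H-chromene-6-carbaldehyde | O=Cc1ccc2OC(C)(C)C=Cc2c1O | intermediate
16 | 5-(methoxymethoxy)-2,2-dimethyl-2H-chromene-6-carbaldehyde | O=Cc1ccc2OC(C)(C)C=Cc2c1OCOC | intermediate
17 | [5-(methoxymethoxy)-2,2-dimethyl-2H-chromen-6-yl]methanol | OCc1ccc2OC(C)(C)C=Cc2c1OCOC | intermediate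
18 | [5-(methoxymethoxy)-2,2-dimethyl-2H-chromen-6-yl]methyl methanesulfonate (formed in the flask) | CS(=O)(=O)OCc1ccc2OC(C)(C)C=Cc2c1OCOC | intermediate
19 | 6-(chloromethyl)-5-(methoxymethoxy)-2,2-dimethyl-2H-chromene | ClCc1ccc2OC(C)(C)C=Cc2c1OCOC | intermediate
20 | {[5-(methoxymethoxy)-2,2-dimethyl-2H-chromen-6-yl]methyl}zinc chloride (formed in the flask) | Cl[Zn]Cc1ccc2OC(C)(C)C=Cc2c1OCOC | intermediate
21 | racemic 1-{6-fluoro-2,4-bis(methoxymethoxy)-3-[3-methyl-3-(triethylsilyloxy)butyl]phenyl}-2-[5-(methoxymethoxy)-2,2-dimethyl-2H-chromen-6-yl]ethan-1-ol | OC(Cc1ccc2OC(C)(C)C=Cc2c1OCOC)c1c(F)cc(OCOC)c(CCC(C)(C)O[Si](CC)(CC)CC)c1OCOC | intermediate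
22 | 1-{6-fluoro-2,4-bis(methoxymethoxy)-3-[3-methyl-3-(triethylsilyloxy)butyl]phenyl}-2-[5-(methoxymethoxy)-2,2-dimethyl-2H-chromen-6-yl]ethan-1-one | O=C(Cc1ccc2OC(C)(C)C=Cc2c1OCOC)c1c(F)cc(OCOC)c(CCC(C)(C)O[Si](CC)(CC)CC)c1OCOC | intermediate
23 | (Z)-1-{6-fluoro-2,4-bis(methoxymethoxy)-3-[3-methyl-3-(triethylsilyloxy)butyl]phenyl}-3-hydroxy-2-[5-(methoxymethoxy)-2,2-dimethyl-2H-chromen-6-yl]prop-2-en-1-one | O/C=C(/c1ccc2c(c1OCOC)C=CC(C)(C)O2)C(=O)c1c(F)cc(OCOC)c(CCC(C)(C)O[Si](CC)(CC)CC)c1OCOC | intermediate
24 | 5,7-bis(methoxymethoxy)-3-[5-(methoxymethoxy)-2,2-dimethyl-2H-chromen-6-yl]-6-[3-methyl-3-(triethylsilyloxy)butyl]-4H-chromen-4-one | CC[Si](CC)(CC)OC(C)(C)CCc1c(OCOC)cc2occ(-c3ccc4c(c3OCOC)C=CC(C)(C)O4)c(=O)c2c1OCOC | intermediate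
25 | Kanzonol T, 5,7-dihydroxy-3-(5-hydroxy-2,2-dimethyl-2H-chromen-6-yl)-6-(3-hydroxy-3-methylbutyl)-4H-chromen-4-one | CC(C)(O)CCc1c(O)cc2occ(-c3ccc4c(c3O)C=CC(C)(C)O4)c(=O)c2c1O | target

## Step count and risks

Total: 15 steps. Longest linear sequence: 11 steps (steps 1 to 6, then 11 to 15); the ring B branch (steps 7 to 10) joins at step 11.

**Step 14 (key step).** The ring is electron-rich and its only activator, the ortho ketone, is flanked by fluorine and an acetal oxygen. The aryl ketone may therefore twist out of conjugation and the addition to C8a may become slow. Retro-Claisen loss of the formyl group, caused by traces of water or by carbonate at high temperature, can then overtake the closure and return 22.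

The fallback keeps fluorine as the marker of O1 but exchanges it for oxygen at the aldehyde stage. There the ring is best activated and no enolisable hydrogen is present. Ring C is then closed by the classical enaminone route. It sets out from 11:
- Allyl alcohol and NaH in DMF should displace fluoride to give the allyloxy aldehyde F1.
- Addition of 20 as in step 11 gives the allyloxy carbinol F2, and Dess–Martin oxidation gives the allyloxy ketone F3.
- Pd(PPh3)4 with morpholine removes the allyl group and gives the 2-hydroxy ketone F4, whose only free phenol is the former fluorine position.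
- Heating F4 with N,N-dimethylformamide dimethyl acetal forms the enaminone, the phenol adds and dimethylamine is expelled, and the route is rejoined at 24.

**Step 3.** The lithiation may partition between the carbon flanked by the two acetal oxygens (coordination control) and the carbons next to fluorine (acidity control). The regioisomeric anion would alkylate at the wrong site or decompose through an aryne; some SN2' allylation is also possible.

The fallback sets out from 2 and fixes the position by electrophilic substitution:
- I2 and NaHCO3 in water, which iodinate resorcinols between the hydroxyls, should give 5-fluoro-2-iodobenzene-1,3-diol F5.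
- MOMCl and iPr2NEt give the iodo bis-acetal F6.
- Sonogashira coupling with 2-methylbut-3-yn-2-ol (Pd(PPh3)2Cl2, CuI, Et3N) gives the arylalkynol F7.
- Hydrogenation over palladium on carbon saturates the triple bond and rejoins the route at 8, so that prenylation and hydration are no longer needed.

**Step 11 (with step 10).** The 2,4-dialkoxybenzylic chloride 19 ionises easily. It may self-alkylate on handling or undergo Wurtz coupling during zinc insertion, and the addition of 20 to the hindered, electron-rich aldehyde may be slow.

The fallback reverses the polarity and avoids any benzylic halide. It sets out from 16 and 9: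
- Corey–Chaykovsky methylenation of 16 (trimethylsulfonium iodide, NaH, DMSO/THF) gives the racemic aryl oxirane F8.
- Meinwald rearrangement with catalytic InCl3 gives the arylacetaldehyde F9.
- 9 is lithiated to 10 as in step 6, transmetalated with CeCl3 at −78 °C to suppress enolisation, and added to F9. This gives 21 directly, where the route is rejoined; step 6's formylation and steps 9 and 10 are then not needed.

**Step 6.** If the temperature rises, 10 may lose LiF to an aryne, or the alkyllithium may attack the fluoroarene.

The fallback sets out from 9. NBS in acetonitrile should brominate one of the two equivalent free ring positions to give the aryl bromide F10. Bromine–magnesium exchange with iPrMgCl·LiCl gives an arylmagnesium that keeps its ortho fluorine well above −78 °C, and DMF then gives 11.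

**Step 15.** Under protic acid the tertiary carbinol may cyclise onto the C5 or C7 hydroxyl to a chroman or dehydrate, and methanol may add to the chromene olefin before the C7 acetal is fully cleaved.

The fallback sets out from 24 and avoids protic acid. TMSOTf with 2,2'-bipyridyl in CH2Cl2 should exchange the three aryl acetals for trimethylsilyl ethers to give the tris(trimethylsilyl) ether F11. Fluoride (TBAF buffered with acetic acid) then removes all four silyl groups and gives 25.

## Further compounds

F1 | step 14 | 6-(allyloxy)-2,4-bis(methoxymethoxy)-3-[3-methyl-3-(triethylsilyloxy)butyl]benzaldehyde | O=Cc1c(OCC=C)cc(OCOC)c(CCC(C)(C)O[Si](CC)(CC)CC)c1OCOC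
F2 | step 14 | racemic 1-{6-(allyloxy)-2,4-bis(methoxymethoxy)-3-[3-methyl-3-(triethylsilyloxy)butyl]phenyl}-2-[5-(methoxymethoxy)-2,2-dimethyl-2H-chromen-6-yl]ethan-1-ol | OC(Cc1ccc2OC(C)(C)C=Cc2c1OCOC)c1c(OCC=C)cc(OCOC)c(CCC(C)(C)O[Si](CC)(CC)CC)c1OCOC
F3 | step 14 | 1-{6-(allyloxy)-2,4-bis(methoxymethoxy)-3-[3-methyl-3-(triethylsilyloxy)butyl]phenyl}-2-[5-(methoxymethoxy)-2,2-dimethyl-2H-chromen-6-yl]ethan-1-one | O=C(Cc1ccc2OC(C)(C)C=Cc2c1OCOC)c1c(OCC=C)cc(OCOC)c(CCC(C)(C)O[Si](CC)(CC)CC)c1OCOC
F4 | step 14 | 1-{6-hydroxy-2,4-bis(methoxymethoxy)-3-[3-methyl-3-(triethylsilyloxy)butyl]phenyl}-2-[5-(methoxymethoxy)-2,2-dimethyl-2H-chromen-6-yl]ethan-1-one | O=C(Cc1ccc2OC(C)(C)C=Cc2c1OCOC)c1c(O)cc(OCOC)c(CCC(C)(C)O[Si](CC)(CC)CC)c1OCOC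
F5 | step 3 | 5-fluoro-2-iodobenzene-1,3-diol | Oc1cc(F)cc(O)c1I
F6 | step 3 | 5-fluoro-2-iodo-1,3-bis(methoxymethoxy)benzene | COCOc1cc(F)cc(OCOC)c1I
F7 | step 3 | 4-[4-fluoro-2,6-bis(methoxymethoxy)phenyl]-2-methylbut-3-yn-2-ol | COCOc1cc(F)cc(OCOC)c1C#CC(C)(C)O
F8 | step 11 | racemic 5-(methoxymethoxy)-2,2-dimethyl-6-(oxiran-2-yl)-2H-chromene | COCOc1c(C2CO2)ccc2OC(C)(C)C=Cc12
F9 | step 11 | 2-[5-(methoxymethoxy)-2,2-dimethyl-2H-chromen-6-yl]acetaldehyde | COCOc1c(CC=O)ccc2OC(C)(C)C=Cc12
F10 | step 6 | ({4-[3-bromo-4-fluoro-2,6-bis(methoxymethoxy)phenyl]-2-methylbutan-2-yl}oxy)triethylsilane | Brc1c(F)cc(OCOC)c(CCC(C)(C)O[Si](CC)(CC)CC)c1OCOC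
F11 | step 15 | 3-[2,2-dimethyl-5-(trimethylsilyloxy)-2H-chromen-6-yl]-6-[3-methyl-3-(triethylsilyloxy)butyl]-5,7-bis(trimethylsilyloxy)-4H-chromen-4-one | CC[Si](CC)(CC)OC(C)(C)CCc1c(O[Si](C)(C)C)cc2occ(-c3ccc4c(c3O[Si](C)(C)C)C=CC(C)(C)O4)c(=O)c2c1O[Si](C)(C)C
A1 | alternative 1 | 5,7-dihydroxy-6-(3-hydroxy-3-methylbutyl)-3-[5-(methoxymethoxy)-2,2-dimethyl-2H-chromen-6-yl]-4H-chromen-4-one (2'-O-methoxymethyl Kanzonol T) | CC(C)(O)CCc1c(O)cc2occ(-c3ccc4c(c3OCOC)C=CC(C)(C)O4)c(=O)c2c1O
A2 | alternative 1 | methyl 5-[5-(methoxymethoxy)-2,2-dimethyl-2H-chromen-6-yl]-2-methyl-4-oxo-4H-pyran-3-carboxylate | COC(=O)c1c(C)occ(-c2ccc3OC(C)(C)C=Cc3c2OCOC)c1=O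
A3 | alternative 1 | 6,6-dimethyltetrahydro-2H-pyran-2-one | CC1(C)CCCC(=O)O1
A4 | alternative 2 | 5-(methoxymethoxy)-2,2-dimethyl-2H-chromene | COCOc1cccc2OC(C)(C)C=Cc12
A5 | alternative 2 | 3-(methoxymethoxy)-2-(trimethylsilyl)phenyl trifluoromethanesulfonate | COCOc1cccc(OS(=O)(=O)C(F)(F)F)c1[Si](C)(C)C
A6 | alternative 3 | 3-[2-hydroxy-3-(3-methylbut-2-en-1-yl)-4-(triisopropylsilyloxy)phenyl]-5,7-bis(methoxymethoxy)-6-[3-methyl-3-(triethylsilyloxy)butyl]-4H-chromen-4-one | CC[Si](CC)(CC)OC(C)(C)CCc1c(OCOC)cc2occ(-c3ccc(O[Si](C(C)C)(C(C)C)C(C)C)c(CC=C(C)C)c3O)c(=O)c2c1OCOC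
A7 | alternative 3 | (E)-1-diazo-4-{5,7-bis(methoxymethoxy)-6-[3-methyl-3-(triethylsilyloxy)butyl]-4-oxo-4H-chromen-3-yl}but-3-en-2-one | CC[Si](CC)(CC)OC(C)(C)CCc1c(OCOC)cc2occ(/C=C/C(=O)C=[N+]=[N-])c(=O)c2c1OCOC
A8 | alternative 3 | triisopropyl[(5-methylhex-4-en-1-yn-1-yl)oxy]silane | CC(C)=CCC#CO[Si](C(C)C)(C(C)C)C(C)C
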